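Everything rests on removing the methyl-bearing naphthalene ring (C1'–C4') from its fusion bond C4a'–C8a'. Because the C5' methoxy group flanks C4a' and the biaryl carbon C8' flanks C8a', this bond is traced back to an unsymmetrical aryne whose reactivity the ether biases. In one operation a four-carbon senecioamide dienolate adds to it and closes the ring. This forges C1'–C8a' and C4'–C4a' and puts the C2' methyl group and a C4' oxygen in place. The precursor is the complete cis-(1R,3S)-N-methyltetrahydroisoquinoline, already bonded through C7 to a 2-bromo-4-methoxyphenyl ring. Aziridine opening, Bischler–Napieralski closure, hydride reduction and a Negishi coupling assemble it. One O-methylation finishes the synthesis.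

Key step: step 8

Assumption: the target SMILES defines C1 (R) and C3 (S) but not the sense of the hindered C7–C8' axis, so the route controls the two centres only; should the axis prove rotationally stable, the atropo-diastereomers arising in step 8 would be separated by chromatography at 20 or 22.

Step 1
Reactants: 1 1-bromo-3,5-dimethoxybenzene; 2 tert-butyl (2S)-2-methylaziridine-1-carboxylate
Product: 4 tert-butyl N-[(2S)-1-(3,5-dimethoxyphenyl)propan-2-yl]carbamate, via 3,5-dimethoxyphenylmagnesium bromide 3 (not isolated)
Conditions: 1, Mg, THF, reflux; then 2, CuBr·SMe2 (10 mol %), THF, −30 → 0 °C; aq NH4Cl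
Reagents that add atoms: none
Why: Copper-catalysed SN2 ring opening of an N-Boc-activated aziridine by an aryl Grignard reagent occurs at the unsubstituted CH2, so the nitrogen-bearing stereocentre of 2 (the future C3, S) is carried over untouched.

Step 2
Reactants: 4 tert-butyl N-[(2S)-1-(3,5-dimethoxyphenyl)propan-2-yl]carbamate
Product: 6 N-[(2S)-1-(3,5-dimethoxyphenyl)propan-2-yl]acetamide, via amine hydrochloride 5 (not isolated)
Conditions: 4 M HCl/dioxane, rt; evaporate; Ac2O, Et3N, CH2Cl2, 0 °C → rt
Reagents that add atoms: acetic anhydride CC(=O)OC(C)=O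
Why: Acidolytic carbamate cleavage followed by N-acylation leaves the stereocentre and the aryl ethers alone, and HCl in dioxane rather than neat trifluoroacetic acid limits tert-butylation of the electron-rich ring.

Step 3
Reactants: 6 N-[(2S)-1-(3,5-dimethoxyphenyl)propan-2-yl]acetamide
Product: 7 (3S)-6,8-dimethoxy-1,3-dimethyl-3,4-dihydroisoquinoline
Conditions: POCl3, MeCN, reflux; basic aqueous work-up
Reagents that add atoms: none
Why: In this Bischler–Napieralski cyclodehydration the activated amide is attacked by a ring carbon ortho to one methoxy group and para to the other, and since the two candidate carbons are equivalent by symmetry a single dihydroisoquinoline should form with C3 intact.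

Step 4
Reactants: 7 (3S)-6,8-dimethoxy-1,3-dimethyl-3,4-dihydroisoquinoline
Product: 8 (1R,3S)-6,8-dimethoxy-1,3-dimethyl-1,2,3,4-tetrahydroisoquinoline
Conditions: NaBH4, MeOH, 0 °C → rt
Reagents that add atoms: none
Why: In this substrate-controlled imine reduction, hydride reaches C1 from the face turned away from the C3 methyl group, which places the C1 methyl group on the same side as the C3 methyl group and sets C1 as R (1,3-cis), the usual outcome for 1,3-dimethyl-3,4-dihydroisoquinolines.

Step 5
Reactants: 8 (1R,3S)-6,8-dimethoxy-1,3-dimethyl-1,2,3,4-tetrahydroisoquinoline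
Product: 9 (1R,3S)-6,8-dimethoxy-1,2,3-trimethyl-1,2,3,4-tetrahydroisoquinoline
Conditions: aq HCHO, NaBH(OAc)3, ClCH2CH2Cl, rt
Reagents that add atoms: formaldehyde C=O
Why: Reductive amination with formaldehyde traps the N-methyleneiminium ion by hydride under nearly neutral conditions, so neither C1 nor C3 can epimerise and over-alkylation is impossible.

Step 6
Reactants: 9 (1R,3S)-6,8-dimethoxy-1,2,3-trimethyl-1,2,3,4-tetrahydroisoquinoline; 10 3-bromo-4-iodoanisole
Product: 13 (1R,3S)-7-(2-bromo-4-methoxyphenyl)-6,8-dimethoxy-1,2,3-trimethyl-1,2,3,4-tetrahydroisoquinoline, via C7 aryllithium 11 (not isolated), via C7 arylzinc chloride 12 (not isolated)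
Conditions: n-BuLi (1.1 equiv), THF, 0 °C → rt; ZnCl2, THF, 0 °C → rt; 10 (1.2 equiv), Pd(PPh3)4 (5 mol %), THF, 60 °C
Reagents that add atoms: none
Why: Directed ortho-metalation removes C7–H, the only hydrogen lying between two methoxy groups, and after transmetalation to zinc the Negishi coupling proceeds by insertion of zerovalent palladium into the carbon–iodine bond of 10 well ahead of the carbon–bromine bond, any rotamers about the new biaryl bond being irrelevant because they converge on one aryne.

Step 7
Reactants: 14 3-methylbut-2-enoyl chloride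
Product: 15 N,N-diethyl-3-methylbut-2-enamide
Conditions: Et2NH (2.2 equiv), CH2Cl2, 0 °C → rt
Reagents that add atoms: diethylamine CCNCC
Why: Aminolysis of an acid chloride gives the amide directly, and any β,γ-unsaturated isomer formed by way of a vinylketene is harmless because it gives the same dienolate on deprotonation.

Step 8
Reactants: 13 (1R,3S)-7-(2-bromo-4-methoxyphenyl)-6,8-dimethoxy-1,2,3-trimethyl-1,2,3,4-tetrahydroisoquinoline; 15 N,N-diethyl-3-methylbut-2-enamide
Product: 20 5-[(1R,3S)-6,8-dimethoxy-1,2,3-trimethyl-1,2,3,4-tetrahydroisoquinolin-7-yl]-8-methoxy-3-methylnaphthalen-1-ol, via lithium dienolate 16 (not isolated), via lithiated bromide 17 (not isolated), via aryne 18 (not isolated), via aryllithium adduct 19 (not isolated)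
Conditions: LiTMP (lithium 2,2,6,6-tetramethylpiperidide, from the amine and n-BuLi, 4.5 equiv), 15 (3 equiv), THF, −78 °C; then 13 in THF added slowly, −78 °C → rt; aq NH4Cl
Reagents that add atoms: none
Why: LiTMP first turns 15 into its extended lithium dienolate 16 and then takes the one ring hydrogen of 13 that is flanked by both Br and OMe, so 17 sheds LiBr and only aryne 18 (C4a'≡C8a') can arise, C8' carrying no hydrogen. The terminal CH2 of 16 bonds to C8a' (C1'–C8a'), which leaves the charge of 19 on C4a' beside the inductively stabilising, lithium-binding C5' methoxy group. This aryllithium attacks the Z-disposed amide carbonyl in a 6-exo-trig addition–elimination (C4'–C4a'), LiNEt2 departs, and the 4H-naphthalenone formed enolises irreversibly to the naphtholate of 20. The reaction type is the established anionic [4+2] benzannulation of haloanisole-derived arynes with senecioamide dienolates to 3-methyl-1-naphthols, used here on a more crowded aryne. No stereocentre is created and C1 and C3 lie far from every site the base attacks; only the C7–C8' axis becomes hindered, and the distant centres are expected to bias it little. The selectivity needed is regiochemical and is secured by the methoxy-induced distortion that makes C8a' the electrophilic terminus, while slow addition of 13 to a threefold excess of 16 is meant to outrun amine addition to 18 and premature protonation of 19.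

Step 9
Reactants: 20 5-[(1R,3S)-6,8-dimethoxy-1,2,3-trimethyl-1,2,3,4-tetrahydroisoquinolin-7-yl]-8-methoxy-3-methylnaphthalen-1-ol
Product: 22 ancistrobrevine A, via sodium naphtholate 21 (not isolated)
Conditions: NaH (1.1 equiv), DMF, 0 °C; MeI (1.0 equiv), 0 °C → rt
Reagents that add atoms: iodomethane CI
Why: In this Williamson ether synthesis the anionic naphtholate in DMF is far more nucleophilic toward MeI than the neutral tertiary amine, which is flanked by two methyl-branched carbons, so a single equivalent of MeI at low temperature should end up on oxygen.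

Compound list

1 | 1-bromo-3,5-dimethoxybenzene | COc1cc(Br)cc(OC)c1 | starting material
2 | tert-butyl (2S)-2-methylaziridine-1-carboxylate | C[C@H]1CN1C(=O)OC(C)(C)C | starting material
3 | 3,5-dimethoxyphenylmagnesium bromide | COc1cc([Mg]Br)cc(OC)c1 | intermediate
4 | tert-butyl N-[(2S)-1-(3,5-dimethoxyphenyl)propan-2-yl]carbamate | COc1cc(C[C@H](C)NC(=O)OC(C)(C)C)cc(OC)c1 | intermediate
5 | (2S)-1-(3,5-dimethoxyphenyl)propan-2-aminium chloride | COc1cc(C[C@H](C)[NH3+])cc(OC)c1.[Cl-] | intermediate
6 | N-[(2S)-1-(3,5-dimethoxyphenyl)propan-2-yl]acetamide | COc1cc(C[C@H](C)NC(C)=O)cc(OC)c1 | intermediate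
7 | (3S)-6,8-dimethoxy-1,3-dimethyl-3,4-dihydroisoquinoline | COc1cc2c(c(OC)c1)C(C)=N[C@@H](C)C2 | intermediate
8 | (1R,3S)-6,8-dimethoxy-1,3-dimethyl-1,2,3,4-tetrahydroisoquinoline | COc1cc2c(c(OC)c1)[C@@H](C)N[C@@H](C)C2 | intermediate
9 | (1R,3S)-6,8-dimethoxy-1,2,3-trimethyl-1,2,3,4-tetrahydroisoquinoline | COc1cc2c(c(OC)c1)[C@@H](C)N(C)[C@@H](C)C2 | intermediate
10 | 3-bromo-4-iodoanisole (2-bromo-1-iodo-4-methoxybenzene) | COc1ccc(I)c(Br)c1 | starting material
11 | [(1R,3S)-6,8-dimethoxy-1,2,3-trimethyl-1,2,3,4-tetrahydroisoquinolin-7-yl]lithium | COc1cc2c(c(OC)c1[Li])[C@@H](C)N(C)[C@@H](C)C2 | intermediate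
12 | [(1R,3S)-6,8-dimethoxy-1,2,3-trimethyl-1,2,3,4-tetrahydroisoquinolin-7-yl]zinc chloride | COc1cc2c(c(OC)c1[Zn]Cl)[C@@H](C)N(C)[C@@H](C)C2 | intermediate
13 | (1R,3S)-7-(2-bromo-4-methoxyphenyl)-6,8-dimethoxy-1,2,3-trimethyl-1,2,3,4-tetrahydroisoquinoline | COc1cc2c(c(OC)c1-c1ccc(OC)cc1Br)[C@@H](C)N(C)[C@@H](C)C2 | intermediate
14 | 3-methylbut-2-enoyl chloride | CC(C)=CC(Cl)=O | starting material
15 | N,N-diethyl-3-methylbut-2-enamide | CCN(CC)C(=O)C=C(C)C | intermediate
16 | lithium 1-(diethylamino)-3-methylbuta-1,3-dien-1-olate | [Li+].[O-]C(=CC(C)=C)N(CC)CC | intermediate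
17 | (1R,3S)-7-(2-bromo-3-lithio-4-methoxyphenyl)-6,8-dimethoxy-1,2,3-trimethyl-1,2,3,4-tetrahydroisoquinoline | COc1cc2c(c(OC)c1-c1ccc(OC)c([Li])c1Br)[C@@H](C)N(C)[C@@H](C)C2 | intermediate
18 | (1R,3S)-7-(2,3-didehydro-4-methoxyphenyl)-6,8-dimethoxy-1,2,3-trimethyl-1,2,3,4-tetrahydroisoquinoline (the 3-methoxy-6-arylbenzyne) | COc1cc2c(c(OC)c1C1=CC=C(OC)C#C1)[C@@H](C)N(C)[C@@H](C)C2 | intermediate
19 | (2Z)-4-{2-[(1R,3S)-6,8-dimethoxy-1,2,3-trimethyl-1,2,3,4-tetrahydroisoquinolin-7-yl]-6-lithio-5-methoxyphenyl}-N,N-diethyl-3-methylbut-2-enamide | COc1cc2c(c(OC)c1-c1ccc(OC)c([Li])c1C/C(C)=C\C(=O)N(CC)CC)[C@@H](C)N(C)[C@@H](C)C2 | intermediate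
20 | 5-[(1R,3S)-6,8-dimethoxy-1,2,3-trimethyl-1,2,3,4-tetrahydroisoquinolin-7-yl]-8-methoxy-3-methylnaphthalen-1-ol | COc1cc2c(c(OC)c1-c1ccc(OC)c3c(O)cc(C)cc13)[C@@H](C)N(C)[C@@H](C)C2 | intermediate
21 | sodium 5-[(1R,3S)-6,8-dimethoxy-1,2,3-trimethyl-1,2,3,4-tetrahydroisoquinolin-7-yl]-8-methoxy-3-methylnaphthalen-1-olate | COc1cc2c(c(OC)c1-c1ccc(OC)c3c([O-])cc(C)cc13)[C@@H](C)N(C)[C@@H](C)C2.[Na+] | intermediate
22 | ancistrobrevine A, (1R,3S)-7-(4,5-dimethoxy-7-methylnaphthalen-1-yl)-6,8-dimethoxy-1,2,3-trimethyl-1,2,3,4-tetrahydroisoquinoline | COc1cc2c(c(OC)c1-c1ccc(OC)c3c(OC)cc(C)cc13)[C@@H](C)N(C)[C@@H](C)C2 | target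

Total step count: 9. Longest linear sequence: 8 steps (steps 1–6, 8 and 9, from 1 to 22); step 7 is a one-step branch.

Steps most likely to fail

Step 8 (aryne benzannulation).
- **Risk:** Crowding by the aryl group on C8' may divert the dienolate to C4a'. The aryl anion may pick up a proton from the neighbouring acidic CH2 or from an amine before it reaches the carbonyl group. Amines may also capture the aryne.
- **Fallback:** The naphthalene is built first and the biaryl bond is formed last, setting out from 15 and 9.
  - Dienolate 16, made from 15 as in step 8, is combined with commercial 3,4-dibromoanisole (COc1ccc(Br)c(Br)c1) and LiTMP.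
  - Lithiation between OMe and Br and loss of LiBr give 3-bromo-6-methoxybenzyne F1, which has only a bromine atom beside the carbon to be attacked.
  - The same annulation then gives 5-bromo-8-methoxy-3-methylnaphthalen-1-ol F2. Bromine opposes the methoxy bias weakly, so any regioisomer would be removed at this inexpensive stage.
  - NaH and MeI give 5-bromo-1,8-dimethoxy-3-methylnaphthalene F3.
  - Arylzinc chloride 12, prepared from 9 as in step 6, is coupled with F3 in a Negishi reaction (Pd2(dba)3, SPhos, THF, 65 °C). No second halide has to be spared here. The sequence returns to the route at 22.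

Step 6 (metalation and Negishi coupling).
- **Risk:** Transmetalation and reductive elimination at a doubly ortho-substituted arylzinc may be slow, which would lead to protodemetalation or homocoupling. A more active catalyst could lose the discrimination between the two halides and consume the bromide.
- **Fallback:** The polarity of the coupling is reversed, setting out from 9 by way of 11.
  - Quenching 11 with I2 gives (1R,3S)-7-iodo-6,8-dimethoxy-1,2,3-trimethyl-1,2,3,4-tetrahydroisoquinoline F4.
  - A Suzuki–Miyaura coupling of F4 with commercial (2-bromo-4-methoxyphenyl)boronic acid (COc1ccc(B(O)O)c(Br)c1; Pd(PPh3)4, K2CO3, dioxane/H2O, 80 °C) engages the iodide in preference to the bromide and returns to the route at 13.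

Step 9 (O-methylation).
- **Risk:** Quaternisation at nitrogen may compete, and the hydrogen-bonded, peri-crowded hydroxyl group may react sluggishly.
- **Fallback:** The free alkyl halide is given up, setting out from 20. A Mitsunobu etherification with methanol (PPh3, DIAD, MeOH, THF, 0 °C → rt) generates the methyl donor only as a methoxyphosphonium ion paired with the naphtholate. The amine therefore stays untouched and 22 is reached directly.

Further compounds
F1 | step 8 | 3-bromo-6-methoxybenzyne (1-bromo-2,3-didehydro-4-methoxybenzene) | COC1=CC=C(Br)C#C1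
F2 | step 8 | 5-bromo-8-methoxy-3-methylnaphthalen-1-ol | COc1ccc(Br)c2cc(C)cc(O)c12
F3 | step 8 | 5-bromo-1,8-dimethoxy-3-methylnaphthalene | COc1ccc(Br)c2cc(C)cc(OC)c12
F4 | step 6 | (1R,3S)-7-iodo-6,8-dimethoxy-1,2,3-trimethyl-1,2,3,4-tetrahydroisoquinoline | COc1cc2c(c(OC)c1I)[C@@H](C)N(C)[C@@H](C)C2
F0 | step 9 | none | none
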